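The trap in this resolution is to take the excess from how selective the catalyst looks, when for south, the flask short of reagent, I reckon it from how much reagent was charged.

| flask | left-handed substrate | right-handed substrate | reagent | free catalyst | remark | time |
|---|---|---|---|---|---|---|
| Saturday's | 29 mM | 29 mM | 0.33 equiv | 2 mol% | run made earlier |  |
| Tuesday's | 29 mM | 29 mM | 1.3 equiv | 2 mol% | run made earlier |  |
| south-west | 29 mM | 29 mM | 1.50 equiv | 2 mol% |  | 20 min |
| south | 29 mM | 29 mM | 0.490 equiv | 2 mol% |  | 20 min |

| run | time / min | right-handed substrate / % | left-handed substrate / % |
|---|---|---|---|
| Saturday's | 1.33 | 51 | 45 |
| Saturday's | 4.00 | 48 | 37 |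
| Saturday's | 6.00 | 51 | 38 |
| Saturday's | 10.0 | 45 | 36 |
| Tuesday's | 0.833 | 47 | 40 |
| Tuesday's | 2.00 | 48 | 26 |
| Tuesday's | 4.00 | 50 | 18 |
| Tuesday's | 10.0 | 52 | 2 |

(scatter of a reading: 2 percentage points)

- free catalyst is single-handed; left-handed substrate and right-handed substrate are mirror images of each other, charged as a racemate, each of them at the stated concentration
- an excess is below zero if the other one leads

- the flask that ends with the higher excess of right-handed substrate over left-handed substrate among what is left of the two, or "neither" when 2 percentage points or less lies between them (south-west / south / neither)
- excess of right-handed substrate over left-handed substrate among what is left of the two at the end, south-west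
- excess of right-handed substrate over left-handed substrate among what is left of the two at the end, south

My first question is whether the right-handed substrate takes any reagent. In Tuesday's run the left-handed substrate falls to 2% of the pair at 10.0 min, while the right-handed one reads 52%. That last reading shows no loss of it beyond the scatter of 2 percentage points, so I cannot put a number on the selectivity factor, and I count the reagent as going to the left-handed substrate.

My second question is how much the reagent can take. Equivalents are counted on the left-handed substrate, which is half of the pair, so, taking one reagent for each substrate converted, the budget, the fraction of the pair the reagent can convert, is the equivalents divided by two. Saturday's budget is 16.5%. Its left-handed readings flatten near 37.0%, a reading of 13 points lost, somewhat under the budget. South's budget is 24.5%, less than the left-handed share, so I expect the reagent to be the limiting reagent in south. With the right-handed substrate whole, the excess is the budget over one minus the budget, the budget excess, and I reckon 32.5%.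

South-west's budget is 75.0%, beyond the left-handed share, so my third question is time. Tuesday's last reading, with the right-handed substrate counted whole, gives an excess of 92.3%, and south-west has more reagent and twice the time, so I expect it above that and far ahead of south.

The forecast says south-west, with 97% for south-west and 30% for south, on the ground that “Only the left-handed substrate visibly reacts”. My south figure stands above its figure.

The flasks give 97.7% for south-west and 31.7% for south, so south-west leads.

    reagent + free catalyst → spent catalyst B (k = 0.290 L mol⁻¹ s⁻¹)
    reagent + catalyst intermediate A → free catalyst + left-handed product (k = 7.70 L mol⁻¹ s⁻¹)
    free catalyst → spent catalyst A (k = 0.00410 s⁻¹)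
    free catalyst + left-handed substrate ⇌ catalyst intermediate A (K = 1000 L mol⁻¹, k = 230 L mol⁻¹ s⁻¹)
    free catalyst + right-handed substrate ⇌ catalyst intermediate B (K = 28.0 L mol⁻¹, k = 53.0 L mol⁻¹ s⁻¹)
    2 free catalyst → spent catalyst C (k = 8.30 L mol⁻¹ s⁻¹)
    reagent + catalyst intermediate B → free catalyst + right-handed product (k = 2.60 L mol⁻¹ s⁻¹)

South ends 0.80 points under its budget excess, with 1.7% of its reagent left. South-west's excess moves by 5 points at 1.17 equiv of reagent or at 1.4 mol% of free catalyst, the nearest such settings below its charge; a shift of that kind is what a run would have to show before the forecast's south-west figure comes into doubt. A neighbouring flask, like south but with 0.200 equiv of reagent, has a budget of 10.0% and a budget excess of 11.1%. It ends at 11.6%, with 1.1% of its reagent left and 39.5% left-handed against 49.9% right-handed substrate.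

The readings were generated by integration for an exercise; scatter was added.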